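**Retrosynthetic overview**
- The target is traced back to its ring-B aldehyde (NaBH4 at the end). The key cut is the ring-A aryl–CH2OH bond: aryl iodide (electrophile) plus Bu3SnCH2OH as a hydroxymethyl carbanion, i.e. formaldehyde with inverted polarity. It is made late, on the unprotected tribromo-triphenol, coupling C–I in the presence of three C–Br.
- The two bromines ortho to OH come from SEAr after demethylation; the iodide handle comes from para-selective iodination of the anisole ring.
- The diaryl ether comes from SNAr of 2-bromo-6-methoxyphenol on 2-fluoro-3,4-dimethoxybenzaldehyde; the formyl group activates the fluoride and later becomes the ring-B CH2OH.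
- No ring is constructed; both benzene rings are purchased. Order of events: ether → iodide → free phenols → bromides → C–C bond → reduction.

Assumption: the target has no stereocentre and its diaryl ether axis is not configurationally defined, so it is made as the single achiral compound.

**Route**

Step 1
Reactants: 1 2-fluoro-3,4-dimethoxybenzaldehyde; 2 2-bromo-6-methoxyphenol
Product: 3 2-(2-bromo-6-methoxyphenoxy)-3,4-dimethoxybenzaldehyde
Conditions: Cs2CO3 (1.5 equiv), DMSO, 110 °C
Reagents that add atoms: none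
Why: SNAr (addition–elimination) in which the phenoxide of 2 displaces the fluoride ortho to the formyl group, which stabilises the Meisenheimer adduct, while the aryl bromide is inert without a metal catalyst; no stereocentre is formed.

Step 2
Reactants: 3 2-(2-bromo-6-methoxyphenoxy)-3,4-dimethoxybenzaldehyde
Product: 4 2-(2-bromo-3-iodo-6-methoxyphenoxy)-3,4-dimethoxybenzaldehyde
Conditions: NIS (1.05 equiv), TFA (0.3 equiv), MeCN, rt, dark
Reagents that add atoms: N-iodosuccinimide, O=C1CCC(=O)N1I
Why: Electrophilic aromatic iodination (SEAr) is expected para to the methoxy group of the bromoanisole ring, the only ring not deactivated by a formyl group, because the ortho position is shielded by the O-methyl group and the flanked central aryloxy oxygen is twisted out of conjugation; no stereocentre is formed.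

Step 3
Reactants: 4 2-(2-bromo-3-iodo-6-methoxyphenoxy)-3,4-dimethoxybenzaldehyde
Product: 5 2-(2-bromo-6-hydroxy-3-iodophenoxy)-3,4-dihydroxybenzaldehyde
Conditions: BBr3 (6 equiv), CH2Cl2, −78 °C to rt; then H2O
Reagents that add atoms: none
Why: Lewis-acid ether cleavage (BBr3 demethylation) removes the three O-methyl groups while the diaryl ether, the aldehyde and the C–Br and C–I bonds are untouched; no stereocentre is formed.

Step 4
Reactants: 5 2-(2-bromo-6-hydroxy-3-iodophenoxy)-3,4-dihydroxybenzaldehyde
Product: 6 5-bromo-2-(2,5-dibromo-6-hydroxy-3-iodophenoxy)-3,4-dihydroxybenzaldehyde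
Conditions: NBS (2.05 equiv), MeCN, 0 °C to rt
Reagents that add atoms: N-bromosuccinimide, O=C1CCC(=O)N1Br
Why: Electrophilic aromatic bromination (SEAr) ortho to free hydroxyls, since on the iodo ring the para position is blocked by iodine and only one ortho position is open, and on the aldehyde ring C5 is ortho to the 4-OH, para to the aryloxy oxygen and meta to CHO, the site at which 2,3,4-trioxygenated benzaldehydes brominate; no stereocentre is formed.

Step 5
Reactants: 6 5-bromo-2-(2,5-dibromo-6-hydroxy-3-iodophenoxy)-3,4-dihydroxybenzaldehyde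
Product: 7 5-bromo-2-[2,5-dibromo-6-hydroxy-3-(hydroxymethyl)phenoxy]-3,4-dihydroxybenzaldehyde
Conditions: Bu3SnCH2OH (1.2 equiv), Pd(PPh3)4 (10 mol %), 1,4-dioxane, 80 °C, Ar, dark
Reagents that add atoms: (tributylstannyl)methanol, CCCC[Sn](CCCC)(CCCC)CO
Why: Stille (Migita–Kosugi) cross-coupling in which the α-stannyl carbinol delivers a hydroxymethyl carbanion, i.e. formaldehyde with inverted polarity (a d1 donor), to the electrophilic C–I carbon, with Pd(0) inserting into C–I far faster than into the three C–Br bonds and base-free conditions tolerating the free phenols, catechol and aldehyde; no stereocentre is formed.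

Step 6
Reactants: 7 5-bromo-2-[2,5-dibromo-6-hydroxy-3-(hydroxymethyl)phenoxy]-3,4-dihydroxybenzaldehyde
Product: 8 6-bromo-3-[2,5-dibromo-6-hydroxy-3-(hydroxymethyl)phenoxy]-4-(hydroxymethyl)benzene-1,2-diol (target)
Conditions: NaBH4 (4 equiv), THF/EtOH, 0 °C; aq NH4Cl
Reagents that add atoms: none
Why: Hydride reduction of the aryl aldehyde to the benzylic alcohol with NaBH4 at 0 °C leaves aryl bromides and phenols untouched, and the buffered quench avoids quinone-methide formation from the p-hydroxybenzyl alcohols; no stereocentre is formed and the achiral target results.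

**Compound list**
1 | 2-fluoro-3,4-dimethoxybenzaldehyde | COc1ccc(C=O)c(F)c1OC | starting material
2 | 2-bromo-6-methoxyphenol | COc1cccc(Br)c1O | starting material
3 | 2-(2-bromo-6-methoxyphenoxy)-3,4-dimethoxybenzaldehyde | COc1ccc(C=O)c(Oc2c(Br)cccc2OC)c1OC | intermediate
4 | 2-(2-bromo-3-iodo-6-methoxyphenoxy)-3,4-dimethoxybenzaldehyde | COc1ccc(C=O)c(Oc2c(Br)c(I)ccc2OC)c1OC | intermediate
5 | 2-(2-bromo-6-hydroxy-3-iodophenoxy)-3,4-dihydroxybenzaldehyde | O=Cc1ccc(O)c(O)c1Oc1c(Br)c(I)ccc1O | intermediate
6 | 5-bromo-2-(2,5-dibromo-6-hydroxy-3-iodophenoxy)-3,4-dihydroxybenzaldehyde | O=Cc1cc(Br)c(O)c(O)c1Oc1c(Br)c(I)cc(Br)c1O | intermediate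
7 | 5-bromo-2-[2,5-dibromo-6-hydroxy-3-(hydroxymethyl)phenoxy]-3,4-dihydroxybenzaldehyde | O=Cc1cc(Br)c(O)c(O)c1Oc1c(Br)c(CO)cc(Br)c1O | intermediate
8 | 6-bromo-3-[2,5-dibromo-6-hydroxy-3-(hydroxymethyl)phenoxy]-4-(hydroxymethyl)benzene-1,2-diol | OCc1cc(Br)c(O)c(Oc2c(CO)cc(Br)c(O)c2O)c1Br | target

**Step count and risks**
Total steps: 6. Longest linear sequence: 6.

The three steps most likely to fail are 5, 2 and 1.

Step 5 (C–I versus C–Br selectivity, catechol on palladium). The fallback sets out from 4 and returns at 8. The same Stille hydroxymethylation is moved to the fully protected stage, where only one C–I and one C–Br are present and no OH is free. Compound 4 with Bu3SnCH2OH and Pd(PPh3)4 in dioxane gives 2-[2-bromo-3-(hydroxymethyl)-6-methoxyphenoxy]-3,4-dimethoxybenzaldehyde F1. Because a benzylic alcohol would not survive BBr3, it is oxidised with MnO2 in CH2Cl2 to 2-bromo-3-(6-formyl-2,3-dimethoxyphenoxy)-4-methoxybenzaldehyde F2. BBr3 then gives 2-bromo-3-(6-formyl-2,3-dihydroxyphenoxy)-4-hydroxybenzaldehyde F3. NBS brominates ortho to the two para-formyl hydroxyls to give 2,5-dibromo-3-(4-bromo-6-formyl-2,3-dihydroxyphenoxy)-4-hydroxybenzaldehyde F4. A double NaBH4 reduction delivers 8. This costs one step more than the main route.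

Step 2 (iodination on the wrong ring or ortho to OMe). The fallback sets out from 2 and returns at 4. The handle is installed before the second ring is present. Acetylation of 2 (Ac2O, pyridine) gives 2-bromo-6-methoxyphenyl acetate F5. NIS/TFA iodinates para to the methoxy group to give 2-bromo-3-iodo-6-methoxyphenyl acetate F6. K2CO3 in MeOH frees 2-bromo-3-iodo-6-methoxyphenol F7. F7 then undergoes the SNAr of step 1 with 1 (Cs2CO3, DMSO) to give 4 directly.

Step 1 (tetra-ortho-substituted diaryl ether by SNAr). The fallback sets out from 1 and returns at 3. The formyl group is exchanged for the slimmer, stronger and base-stable nitrile activator. Compound 1 with NH2OH·HCl in hot DMSO gives, through (E)-2-fluoro-3,4-dimethoxybenzaldehyde oxime F8, 2-fluoro-3,4-dimethoxybenzonitrile F9. SNAr of F9 with 2 (Cs2CO3, DMSO) gives 2-(2-bromo-6-methoxyphenoxy)-3,4-dimethoxybenzonitrile F10. DIBAL-H in toluene at −78 °C followed by aqueous HCl returns aldehyde 3.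

**Further compounds**
F1 | step 5 | 2-[2-bromo-3-(hydroxymethyl)-6-methoxyphenoxy]-3,4-dimethoxybenzaldehyde | COc1ccc(C=O)c(Oc2c(Br)c(CO)ccc2OC)c1OC
F2 | step 5 | 2-bromo-3-(6-formyl-2,3-dimethoxyphenoxy)-4-methoxybenzaldehyde | COc1ccc(C=O)c(Oc2c(Br)c(C=O)ccc2OC)c1OC
F3 | step 5 | 2-bromo-3-(6-formyl-2,3-dihydroxyphenoxy)-4-hydroxybenzaldehyde | O=Cc1ccc(O)c(O)c1Oc1c(Br)c(C=O)ccc1O
F4 | step 5 | 2,5-dibromo-3-(4-bromo-6-formyl-2,3-dihydroxyphenoxy)-4-hydroxybenzaldehyde | O=Cc1cc(Br)c(O)c(O)c1Oc1c(Br)c(C=O)cc(Br)c1O
F5 | step 2 | 2-bromo-6-methoxyphenyl acetate | COc1cccc(Br)c1OC(C)=O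
F6 | step 2 | 2-bromo-3-iodo-6-methoxyphenyl acetate | COc1ccc(I)c(Br)c1OC(C)=O
F7 | step 2 | 2-bromo-3-iodo-6-methoxyphenol | COc1ccc(I)c(Br)c1O
F8 | step 1 | (E)-2-fluoro-3,4-dimethoxybenzaldehyde oxime | COc1ccc(/C=N/O)c(F)c1OC
F9 | step 1 | 2-fluoro-3,4-dimethoxybenzonitrile | COc1ccc(C#N)c(F)c1OC
F10 | step 1 | 2-(2-bromo-6-methoxyphenoxy)-3,4-dimethoxybenzonitrile | COc1ccc(C#N)c(Oc2c(Br)cccc2OC)c1OC
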